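Remark on numbering and stereochemistry: the ring atoms are numbered as in germacrane (C1H=C10(CH3), C9H2, C8 aryl ester, C7 isopropyl, C6 OH, C5 and C4(CH3) epoxide, C3H2, C2H2), which makes target 31 the (1(10)E,4R,5R,6R,7S,8S) isomer; the chair analysis below requires (S)-(+)-carvone and a (Z)-enol ether.

## The problem

Target 31 is a germacrane: a ten-membered carbocycle with an (E)-trisubstituted alkene (C1=C10) and a trans-trisubstituted epoxide (C4–C5), a ring size that resists end-to-end closure and, once both units are in place, invites transannular reactions. Five contiguous stereocentres, C4 to C8, have to be set. The C8 oxygen can control C6 in the 1,3-anti sense by internal hydride delivery, C7 between them is epimerisable as long as C6 is a ketone, and C4 and C5 lie too far from C8 to be controlled by it, so they are best taken from the chiral pool. The fragile groups are the epoxide (next to a free alcohol and across the ring from the alkene), the aryl ester 1,3 to a free hydroxyl (acyl shift), and every intermediate with a C6 carbonyl and a C8 oxygen (E1cB loss, retro-aldol opening). The enabling feature is that C1 to C6, with methyl and oxygen on C4 and oxygen on C5 and C6, map onto the ring of a p-menthane. If C1 bears an isopropenyl group (C10, its methyl, C9) and C6 bears a hydroxyl and a C7=C8 enol ether, then C9=C10–C1–C6–C7=C8 is a 3-hydroxy-1,5-diene whose alkoxide, by a [3,3] shift, forms C8–C9 and breaks C1–C6, so that the ten-membered ring arises by ring expansion. A cis-4,5-diol on the cyclohexane becomes the trans-epoxide by one inversion at C5, so no (E,E)-diene is ever needed.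

## Retrosynthesis

**Epoxide (31 back to 28).** The O–C5 bond of the epoxide is cut, leading through silyl ether 30 and mesylate 29 to cis-diol 28. The alternative, epoxidising a C4=C5 alkene, would need the Cope-labile (E,E)-1,5-diene and a face-selective oxidant. The displacement needs only that the tertiary C4 oxygen attacks C5 with inversion. The 6-OH is masked as a TBS ether (30, 28, 27) because mesylation cannot distinguish the two secondary alcohols at C5 and C6. The forward steps must cleave the acetonide of 27 without losing silicon, close the epoxide with a non-nucleophilic base, and remove silicon without an acyl shift.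

**Ester and C6 carbinol (26 back to 23 and 24).** The acyl–O8 bond and the C6–H bond are cut together, giving β-hydroxy ketone 23 and 3,4,5-trimethoxybenzaldehyde 24 (Evans–Tishchenko). Reduction followed by acylation would need a separate O8/O6 discrimination. The Tishchenko step sets C6 anti to C8 and places the ester in one operation.

**C8 ether (23 back to 22).** The free C8 hydroxyl is traced to a 4-methoxybenzyl ether, which survives strong base and is removed oxidatively under neutral conditions.

**Ring (22 back to 19).** The C8–C9 bond is cut and C1–C6 is reconnected, an anionic oxy-Cope transform. The ten-membered ketone 22 collapses to cyclohexanol 19, which has two alkenyl groups trans on adjacent carbons. The chair transition state gives the (E)-alkene because the C1–C2 bond is equatorial. C8 depends on the handedness of the chair (set by C1) and on whether the enol ether oxygen is axial or equatorial. Two pairings give 8S together with the required 4,5-diol: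

- (a) diol oxygens trans to the isopropenyl group with an (E)-enol ether (oxygen equatorial);
- (b) diol oxygens cis to the isopropenyl group with a (Z)-enol ether (oxygen axial).

Pairing (b) is chosen for four reasons:

- Reduction and hydroxyl-directed epoxidation of a carvone deliver the cis arrangement directly.
- The reacting chair of 19 then has the C4 methyl and both alkenyl groups equatorial, whereas (a) forces the methyl axial.
- The (Z)-enol ether comes from an alkenyl metal with metal and oxygen cis, the stable arrangement. The trans isomer needed for (a) loses alkoxide by anti elimination.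
- The outer face of the resulting enolate leads to the required C7 configuration in (b) and to its epimer in (a).

The price is an axial alkoxy group in the chair.

**Side chain (19 back to 10 and 16).** The C6–C7 bond is cut, giving ketone 10 and bromo enol ether 16 (as its organocerium). Addition must occur from the equatorial direction, which the axial C4–O bond of the cis-fused dioxolane enforces.

**Bromo enol ether (16 back to 11 and 12).** 16 is traced through enol ether 14 and acetal 13 to 3-methylbutanal 11 and two molecules of 4-methoxybenzyl alcohol 12. C8 is the aldehyde carbon and C7 the α-carbon.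

**Ketone (10 back to 1).** 10 is an isopulegone with a cis-diol. It is traced through alcohol 9, triol 8, epoxy diol 7, diol 6, hydroxy ketone 5 and silyl dienol ether 3 to (S)-carvone 1. This amounts to α′-oxygenation plus a 1,2-carbonyl transposition, in which the carvone carbonyl carbon becomes C5 and the ring alkene becomes C4/C3.

## Roads not taken

Alternative 1: Cuts C6–C7 and O–C8. NaOCl would turn the open-chain epoxy aldoxime A1 into a nitrile oxide at C6, which adds across the tethered (Z)-C7=C8 alkene to give isoxazoline A2.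
- Merits: carbocycle, C7 and C8 are set in one suprafacial event; N–O cleavage reveals the β-hydroxy ketone with the epoxide already in place; few protecting groups.
- Weak points: the ten-membered ring must close end to end against entropy and transannular strain. The nitrile oxide carbon must bond to the distal, isopropyl-bearing carbon of a 1,2-dialkyl alkene with little electronic bias. Dimerisation competes. Reductive N–O cleavage must spare an α,β-epoxy ketone.
- Comparison: this road is shorter after ring closure and avoids a β-alkoxy enolate. The chosen plan sets against it a ring-forming step precedented for this ring size, with alkene geometry and C8 dictated by a chair.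

Alternative 2: Cuts C4–C5 and O–C5. LiN(SiMe3)2 would enolise chloromethyl ketone A3 at C5; addition to the C4 methyl ketone and chloride displacement give epoxy ketone A4.
- Merits: ring and epoxide form together at the final oxidation level, and the diol-to-epoxide sequence disappears.
- Weak points: a medium ring closed by a reversible aldol addition to a methyl ketone. Enolisation competes at the methyl ketone and at C7. The C7 proton is β to the C8 silyloxy group, so epimerisation and E1cB loss are likely. C4 and C5 must be induced across the ring by C7 and C8.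
- Comparison: more convergent on paper, but the chosen plan takes C4 and C5 from the chiral pool.

Alternative 3: Cuts C1–C2. 9-BBN would hydroborate the terminal alkene of dienyl iodide A5, and Pd(dppf)Cl2 with Cs2CO3 would couple C2 with the C1 vinyl iodide to give diene A6.
- Merits: C6, C7 and C8 are set in open-chain chemistry with the same Tishchenko logic. Both alkene geometries are fixed before closure. No C7 protonation and no β-alkoxy enolate are involved. In stereocontrol at C6 to C8 and in convergence this road is better.
- Weak points: closing a strained ten-membered (E,E)-1,5-diene by cross-coupling has little precedent. The product can undergo Cope rearrangement to a divinylcyclohexane on warming. A late chemo- and face-selective epoxidation of C4=C5 remains.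
- Comparison: the chosen plan sets against it a ring formation driven by enolate formation and a route that never passes through the (E,E)-diene.

Key step: step 12

## Route

Step 1
Reactants: 1 (S)-(+)-carvone
Product: 3 trimethyl{[(6S)-3-methyl-6-(prop-1-en-2-yl)cyclohexa-1,3-dien-2-yl]oxy}silane, via lithium dienolate 2 (not isolated)
Conditions: LiN(iPr)2, THF, −78 °C; TMSCl, −78 → 0 °C
Reagents that add atoms: chlorotrimethylsilane, C[Si](C)(C)Cl
Why: Kinetic deprotonation of the enone at the α′-CH2 gives the cross-conjugated dienolate, which is silylated on oxygen; the stereocentre is untouched.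

Step 2
Reactants: 3 silyl dienol ether
Product: 5 (5R,6R)-6-hydroxy-2-methyl-5-(prop-1-en-2-yl)cyclohex-2-en-1-one, via silyloxy ketone 4 (not isolated)
Conditions: mCPBA, NaHCO3, CH2Cl2, −20 → 0 °C; then 1 M HCl, THF, 0 °C
Reagents that add atoms: 3-chloroperbenzoic acid, OOC(=O)c1cccc(Cl)c1
Why: Rubottom oxidation of a 2-silyloxy-1,3-diene: the peracid attacks the electron-rich enol ether bond anti to the neighbouring isopropenyl group, silyl shift gives the α-silyloxy ketone, and dilute acid frees the trans α′-hydroxy enone.

Step 3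
Reactants: 5 hydroxy enone
Product: 6 (1R,2R,6R)-3-methyl-6-(prop-1-en-2-yl)cyclohex-3-ene-1,2-diol
Conditions: NaBH4, CeCl3·7H2O, MeOH, −78 → 0 °C
Reagents that add atoms: none
Why: Luche 1,2-reduction; axial hydride attack on the half-chair with both substituents equatorial should give the equatorial allylic alcohol, cis (1,3) to the isopropenyl group and trans to the neighbouring OH, which sets the future C5 oxygen.

Step 4
Reactants: 6 diol
Product: 7 (1S,2S,3R,4R,6R)-1-methyl-4-(prop-1-en-2-yl)-7-oxabicyclo[4.1.0]heptane-2,3-diol
Conditions: t-BuOOH, VO(acac)2 (3 mol%), CH2Cl2, 0 → 25 °C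
Reagents that add atoms: tert-butyl hydroperoxide, CC(C)(C)OO
Why: Vanadium-catalysed hydroxyl-directed epoxidation; the allylic OH delivers the peroxide to its own face of the ring alkene and leaves the isopropenyl group alone, which sets the future C4 oxygen.

Step 5
Reactants: 7 epoxy diol
Product: 8 (1R,2S,3R,4R)-1-methyl-4-(prop-1-en-2-yl)cyclohexane-1,2,3-triol
Conditions: LiAlH4, THF, 0 → 40 °C; aqueous NaOH work-up
Reagents that add atoms: none
Why: Hydride opens the trisubstituted epoxide at the secondary carbon in the trans-diaxial (Fürst–Plattner) sense; the tertiary C–O bond is retained, so the cis-1,2-diol results.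

Step 6
Reactants: 8 triol
Product: 9 (3aS,4R,5R,7aR)-2,2,7a-trimethyl-5-(prop-1-en-2-yl)hexahydro-1,3-benzodioxol-4-ol
Conditions: 2,2-dimethoxypropane, PPTS (cat.), acetone, 25 °C
Reagents that add atoms: 2,2-dimethoxypropane, COC(C)(C)OC
Why: Acetonide formation under equilibrating conditions should select the cis (axial/equatorial) diol over the trans-diequatorial pair, since only the former gives an unstrained cis-fused dioxolane.

Step 7
Reactants: 9 acetonide alcohol
Product: 10 (3aR,5R,7aR)-2,2,7a-trimethyl-5-(prop-1-en-2-yl)tetrahydro-1,3-benzodioxol-4(3aH)-one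
Conditions: Dess–Martin periodinane, NaHCO3, CH2Cl2, 0 → 25 °C
Reagents that add atoms: none
Why: Dess–Martin oxidation under buffered, neutral conditions gives the β,γ-unsaturated ketone without moving the double bond into conjugation; the isopropenyl group is already equatorial, so C1 has no reason to epimerise.

Step 8
Reactants: 11 3-methylbutanal; 12 4-methoxybenzyl alcohol (two equivalents)
Product: 13 3-methylbutanal bis(4-methoxybenzyl) acetal
Conditions: 12 (2.2 equiv), PPTS (cat.), 4 Å molecular sieves, CH2Cl2, 25 °C
Reagents that add atoms: 4-methoxybenzyl alcohol (the second equivalent of 12), COc1ccc(CO)cc1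
Why: Acid-catalysed acetalisation driven by removal of water: two molecules of 12 condense with the aldehyde carbon of 11 through the hemiacetal and the oxocarbenium ion, and the weak acid spares the benzylic alcohol.

Step 9
Reactants: 13 acetal
Product: 14 1-methoxy-4-{[(3-methylbut-1-en-1-yl)oxy]methyl}benzene (E/Z mixture)
Conditions: TMSOTf, iPr2NEt, CH2Cl2, −20 → 25 °C
Reagents that add atoms: none
Why: Silyl triflate ionises the acetal to the oxocarbenium ion and the hindered amine removes the α-proton (acetal-to-enol-ether elimination); both alkene isomers converge in step 10.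

Step 10
Reactants: 14 enol ether
Product: 16 (Z)-1-{[(2-bromo-3-methylbut-1-en-1-yl)oxy]methyl}-4-methoxybenzene, via dibromo ether 15 (not isolated)
Conditions: Br2, CH2Cl2, −78 °C; then Et3N, −78 → 25 °C
Reagents that add atoms: bromine, BrBr
Why: Bromination and dehydrobromination of an enol ether, as in the preparation of 5-bromo-3,4-dihydro-2H-pyran: the α-bromo ether ionises and the amine removes the proton on the brominated carbon; bromine should end cis to oxygen, with isopropyl trans to the ether.

Step 11
Reactants: 16 (Z)-bromo enol ether; 10 ketone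
Product: 19 (3aS,4R,5R,7aR)-4-{(1Z)-1-[(4-methoxybenzyl)oxy]-3-methylbut-1-en-2-yl}-2,2,7a-trimethyl-5-(prop-1-en-2-yl)hexahydro-1,3-benzodioxol-4-ol, via alkenyllithium 17 (not isolated), via alkenylcerium dichloride 18 (not isolated)
Conditions: 16, t-BuLi (2 equiv), THF, −78 °C; CeCl3, −78 °C; then 10, −78 °C; aqueous NH4Cl
Reagents that add atoms: none
Why: Bromine–lithium exchange with retention gives the alkenyllithium with metal and oxygen cis (chelated, no anti elimination), and the organocerium adds without enolising 10; attack from the equatorial direction, away from the axial C4–O bond of the cis-fused dioxolane, should give the axial alcohol with the new alkenyl group equatorial and trans to isopropenyl (C6 set).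

Step 12
Reactants: 19 tertiary alcohol
Product: 22 (1(10)E,4R,5R,7R,8S)-4,5-(isopropylidenedioxy)-8-[(4-methoxybenzyl)oxy]germacr-1(10)-en-6-one, via potassium alkoxide 20 (not isolated), via potassium enolate 21 (not isolated)
Conditions: KH, 18-crown-6, THF, 0 → 25 °C; then cannulated into AcOH/THF, −78 °C
Reagents that add atoms: none
Why: KH forms the tertiary alkoxide, whose donor effect weakens the C1–C6 bond, and the 3-oxido-1,5-diene undergoes an anionic oxy-Cope rearrangement, the known ring expansion of trans-1,2-dialkenylcyclohexanols to (E)-cyclodec-5-enones. The [3,3] shift runs through a chair (C9, C10, C1, C6, C7, C8) fused trans-diequatorially to the cyclohexane; it forms C8–C9 and breaks C1–C6. The ten-membered ring is therefore made by ring expansion inside a six-membered transition state and not by end-to-end cyclisation, and enolate formation drives it. The equatorial C1–C2 bond places C2 trans to C9, which gives the (E)-C1=C10 alkene. C8 is set by the (Z)-enol ether, which puts the ether oxygen axial, together with the handedness of the chair, which is fixed by the carvone-derived C1 centre; this should give 8S. The enolate leaves the chair as a single planar-chiral form with C5 and C8 trans across C6=C7 and its inner face covered by the ring, so cold inverse quench should protonate the outer face and give the C7 configuration drawn (7R here; 7S in 31 by priority change only). The step needs chair over boat, which the trans-diequatorial alkenyl groups secure because a boat would require an eclipsed C10–C1–C6–C7 torsion. It also needs protonation before E1cB loss of the C8 alkoxide, which is helped by the C8–O bond lying near the nodal plane of the nascent enolate and by the −78 °C acid quench.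

Step 13
Reactants: 22 ten-membered ketone
Product: 23 (1(10)E,4R,5R,7R,8S)-8-hydroxy-4,5-(isopropylidenedioxy)germacr-1(10)-en-6-one
Conditions: DDQ, CH2Cl2/pH 7 buffer, 0 °C
Reagents that add atoms: none
Why: Oxidative cleavage of the 4-methoxybenzyl ether through its benzylic cation under neutral, buffered conditions that leave the β-hydroxy ketone, acetonide and alkene alone.

Step 14
Reactants: 23 β-hydroxy ketone; 24 3,4,5-trimethoxybenzaldehyde
Product: 26 (1(10)E,4R,5S,6R,7S,8S)-6-hydroxy-4,5-(isopropylidenedioxy)germacr-1(10)-en-8-yl 3,4,5-trimethoxybenzoate, via samarium-bound hemiacetal 25 (not isolated)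
Conditions: 24 (5 equiv), SmI2 (0.3 equiv, premixed with 24), THF, −10 °C
Reagents that add atoms: none
Why: Evans–Tishchenko reaction: the C8 hydroxyl forms a hemiacetal with the aldehyde on trivalent samarium, and its C–H is delivered through a six-membered chair to the C6 carbonyl, giving the C8 ester and the 6-OH 1,3-anti to it; premixing consumes the divalent samarium so that none meets the α-alkoxy ketone.

Step 15
Reactants: 26 hydroxy ester
Product: 27 (1(10)E,4R,5S,6R,7R,8S)-6-[(tert-butyldimethylsilyl)oxy]-4,5-(isopropylidenedioxy)germacr-1(10)-en-8-yl 3,4,5-trimethoxybenzoate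
Conditions: TBSOTf, 2,6-lutidine, CH2Cl2, −78 → 0 °C
Reagents that add atoms: tert-butyldimethylsilyl trifluoromethanesulfonate, CC(C)(C)[Si](C)(C)OS(=O)(=O)C(F)(F)F
Why: Silyl triflate with a hindered pyridine silylates the crowded secondary alcohol; this differentiates O6 from O5 before the diol is released.

Step 16
Reactants: 27 silyl ether acetonide
Product: 28 (1(10)E,4R,5S,6R,7R,8S)-6-[(tert-butyldimethylsilyl)oxy]-4,5-dihydroxygermacr-1(10)-en-8-yl 3,4,5-trimethoxybenzoate
Conditions: AcOH/H2O (4:1), 40 °C
Reagents that add atoms: none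
Why: Acid hydrolysis of the isopropylidene acetal; the hindered secondary silyl ether and the aryl ester should survive aqueous acetic acid, which is too weak to protonate the lone trisubstituted alkene.

Step 17
Reactants: 28 diol
Product: 30 (1(10)E,4R,5R,6R,7R,8S)-6-[(tert-butyldimethylsilyl)oxy]-4,5-epoxygermacr-1(10)-en-8-yl 3,4,5-trimethoxybenzoate, via mesylate 29 (not isolated)
Conditions: MsCl, Et3N, CH2Cl2, −20 °C; then DBU, 25 °C
Reagents that add atoms: none
Why: Mesylation selects the secondary over the tertiary hydroxyl; the C4 oxygen then displaces the mesylate with inversion at C5 (intramolecular SN2), turning the cis-diol into the trans-epoxide with C4 unchanged, and the non-nucleophilic base spares the ester.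

Step 18
Reactants: 30 silyl ether epoxide
Product: 31 (1(10)E,4R,5R,6R,7S,8S)-4,5-epoxy-6-hydroxygermacr-1(10)-en-8-yl 3,4,5-trimethoxybenzoate (target)
Conditions: TBAF, AcOH (1:1), THF, 0 → 25 °C
Reagents that add atoms: none
Why: Fluoride cleaves the silyl ether; the acetic acid buffer keeps free alkoxide from forming, so the aryl ester should not shift from O8 to O6 and the neighbouring epoxide should not migrate.

## Compound list

1 | (S)-(+)-carvone, (5S)-2-methyl-5-(prop-1-en-2-yl)cyclohex-2-en-1-one | CC1=CC[C@@H](CC1=O)C(C)=C | starting material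
2 | lithium (6S)-3-methyl-6-(prop-1-en-2-yl)cyclohexa-1,3-dien-2-olate | C1=C(O[Li])C(C)=CC[C@@H]1C(C)=C | intermediate
3 | trimethyl{[(6S)-3-methyl-6-(prop-1-en-2-yl)cyclohexa-1,3-dien-2-yl]oxy}silane | C1=C(O[Si](C)(C)C)C(C)=CC[C@@H]1C(C)=C | intermediate
4 | (5R,6R)-2-methyl-5-(prop-1-en-2-yl)-6-[(trimethylsilyl)oxy]cyclohex-2-en-1-one | C[Si](C)(C)O[C@H]1C(=O)C(C)=CC[C@@H]1C(C)=C | intermediate
5 | (5R,6R)-6-hydroxy-2-methyl-5-(prop-1-en-2-yl)cyclohex-2-en-1-one (OH trans to isopropenyl) | O[C@H]1C(=O)C(C)=CC[C@@H]1C(C)=C | intermediate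
6 | (1R,2R,6R)-3-methyl-6-(prop-1-en-2-yl)cyclohex-3-ene-1,2-diol | O[C@H]1[C@H](O)C(C)=CC[C@@H]1C(C)=C | intermediate
7 | (1S,2S,3R,4R,6R)-1-methyl-4-(prop-1-en-2-yl)-7-oxabicyclo[4.1.0]heptane-2,3-diol | O[C@H]1[C@H](O)[C@]2(C)O[C@@H]2C[C@@H]1C(C)=C | intermediate
8 | (1R,2S,3R,4R)-1-methyl-4-(prop-1-en-2-yl)cyclohexane-1,2,3-triol | O[C@H]1[C@H](O)[C@@](O)(C)CC[C@@H]1C(C)=C | intermediate
9 | (3aS,4R,5R,7aR)-2,2,7a-trimethyl-5-(prop-1-en-2-yl)hexahydro-1,3-benzodioxol-4-ol | O[C@H]1[C@@H]2OC(C)(C)O[C@]2(C)CC[C@@H]1C(C)=C | intermediate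
10 | (3aR,5R,7aR)-2,2,7a-trimethyl-5-(prop-1-en-2-yl)tetrahydro-1,3-benzodioxol-4(3aH)-one | O=C1[C@@H]2OC(C)(C)O[C@]2(C)CC[C@@H]1C(C)=C | intermediate
11 | 3-methylbutanal | CC(C)CC=O | starting material
12 | 4-methoxybenzyl alcohol | COc1ccc(CO)cc1 | starting material
13 | 3-methylbutanal bis(4-methoxybenzyl) acetal | COc1ccc(COC(CC(C)C)OCc2ccc(OC)cc2)cc1 | intermediate
14 | 1-methoxy-4-{[(3-methylbut-1-en-1-yl)oxy]methyl}benzene (E/Z mixture) | COc1ccc(COC=CC(C)C)cc1 | intermediate
15 | 1-[(1,2-dibromo-3-methylbutoxy)methyl]-4-methoxybenzene (diastereomer mixture) | COc1ccc(COC(Br)C(Br)C(C)C)cc1 | intermediate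
16 | (Z)-1-{[(2-bromo-3-methylbut-1-en-1-yl)oxy]methyl}-4-methoxybenzene (Br cis to O) | COc1ccc(CO/C=C(\Br)C(C)C)cc1 | intermediate
17 | {(1E)-1-[(4-methoxybenzyl)oxy]-3-methylbut-1-en-2-yl}lithium (Li cis to O) | COc1ccc(CO/C=C(\[Li])C(C)C)cc1 | intermediate
18 | dichloro{(1Z)-1-[(4-methoxybenzyl)oxy]-3-methylbut-1-en-2-yl}cerium (Ce cis to O) | COc1ccc(CO/C=C(\[Ce](Cl)Cl)C(C)C)cc1 | intermediate
19 | (3aS,4R,5R,7aR)-4-{(1Z)-1-[(4-methoxybenzyl)oxy]-3-methylbut-1-en-2-yl}-2,2,7a-trimethyl-5-(prop-1-en-2-yl)hexahydro-1,3-benzodioxol-4-ol | O[C@]1(/C(C(C)C)=C\OCc2ccc(OC)cc2)[C@@H]3OC(C)(C)O[C@]3(C)CC[C@@H]1C(C)=C | intermediate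
20 | potassium alkoxide of 19 | [K]O[C@]1(/C(C(C)C)=C\OCc2ccc(OC)cc2)[C@@H]3OC(C)(C)O[C@]3(C)CC[C@@H]1C(C)=C | intermediate
21 | potassium C6=C7 enolate of 22 (C5 and C8 trans across the enolate double bond, 8S) | COc1ccc(CO[C@H]2C/C(C)=C/CC[C@@]3(C)OC(C)(C)O[C@H]3/C(O[K])=C2\C(C)C)cc1 | intermediate
22 | (1(10)E,4R,5R,7R,8S)-4,5-(isopropylidenedioxy)-8-[(4-methoxybenzyl)oxy]germacr-1(10)-en-6-one | COc1ccc(CO[C@H]2C/C(C)=C/CC[C@@]3(C)OC(C)(C)O[C@H]3C(=O)[C@@H]2C(C)C)cc1 | intermediate
23 | (1(10)E,4R,5R,7R,8S)-8-hydroxy-4,5-(isopropylidenedioxy)germacr-1(10)-en-6-one | O[C@H]1C/C(C)=C/CC[C@@]2(C)OC(C)(C)O[C@H]2C(=O)[C@@H]1C(C)C | intermediate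
24 | 3,4,5-trimethoxybenzaldehyde | COc1cc(C=O)cc(OC)c1OC | starting material
25 | O8 hemiacetal of 23 with 24 (samarium-bound; hemiacetal carbon of either configuration) | COc1cc(C(O)O[C@H]2C/C(C)=C/CC[C@@]3(C)OC(C)(C)O[C@H]3C(=O)[C@@H]2C(C)C)cc(OC)c1OC | intermediate
26 | (1(10)E,4R,5S,6R,7S,8S)-6-hydroxy-4,5-(isopropylidenedioxy)germacr-1(10)-en-8-yl 3,4,5-trimethoxybenzoate | COc1cc(C(=O)O[C@H]2C/C(C)=C/CC[C@@]3(C)OC(C)(C)O[C@H]3[C@H](O)[C@@H]2C(C)C)cc(OC)c1OC | intermediate
27 | (1(10)E,4R,5S,6R,7R,8S)-6-[(tert-butyldimethylsilyl)oxy]-4,5-(isopropylidenedioxy)germacr-1(10)-en-8-yl 3,4,5-trimethoxybenzoate | COc1cc(C(=O)O[C@H]2C/C(C)=C/CC[C@@]3(C)OC(C)(C)O[C@H]3[C@H](O[Si](C)(C)C(C)(C)C)[C@@H]2C(C)C)cc(OC)c1OC | intermediate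
28 | (1(10)E,4R,5S,6R,7R,8S)-6-[(tert-butyldimethylsilyl)oxy]-4,5-dihydroxygermacr-1(10)-en-8-yl 3,4,5-trimethoxybenzoate | COc1cc(C(=O)O[C@H]2C/C(C)=C/CC[C@@](C)(O)[C@@H](O)[C@H](O[Si](C)(C)C(C)(C)C)[C@@H]2C(C)C)cc(OC)c1OC | intermediate
29 | (1(10)E,4R,5S,6R,7R,8S)-6-[(tert-butyldimethylsilyl)oxy]-4-hydroxy-5-[(methylsulfonyl)oxy]germacr-1(10)-en-8-yl 3,4,5-trimethoxybenzoate | COc1cc(C(=O)O[C@H]2C/C(C)=C/CC[C@@](C)(O)[C@@H](OS(C)(=O)=O)[C@H](O[Si](C)(C)C(C)(C)C)[C@@H]2C(C)C)cc(OC)c1OC | intermediate
30 | (1(10)E,4R,5R,6R,7R,8S)-6-[(tert-butyldimethylsilyl)oxy]-4,5-epoxygermacr-1(10)-en-8-yl 3,4,5-trimethoxybenzoate | COc1cc(C(=O)O[C@H]2C/C(C)=C/CC[C@@]3(C)O[C@@H]3[C@H](O[Si](C)(C)C(C)(C)C)[C@@H]2C(C)C)cc(OC)c1OC | intermediate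
31 | (1(10)E,4R,5R,6R,7S,8S)-4,5-epoxy-6-hydroxygermacr-1(10)-en-8-yl 3,4,5-trimethoxybenzoate | COc1cc(C(=O)O[C@H]2C/C(C)=C/CC[C@@]3(C)O[C@@H]3[C@H](O)[C@@H]2C(C)C)cc(OC)c1OC | target

## Step count and risks

Total step count: 18. Longest linear sequence: 15 steps from (S)-carvone (steps 1–7 and 11–18); the side-chain branch (steps 8–10) joins at step 11.

**Step 12 (key step).** The most likely failure is E1cB loss of the C8 alkoxide from the potassium enolate before the quench, once the ring relaxes and the C8–O bond aligns with the enolate. Protonation at C7 from the inner face, or a slow shift because the ether must sit axial beside the alkoxide, are lesser concerns; leaving out the crown ether so that potassium bridges both oxygens would address the latter. The fallback accepts the elimination. Starting from 19, the same base at 25 °C for longer should give the enone (1(10)E,7Z)-4,5-(isopropylidenedioxy)germacra-1(10),7-dien-6-one F1. Copper-catalysed conjugate borylation (CuCl, NaOtBu, a chiral bisphosphine, bis(pinacolato)diboron, MeOH, THF) would put boron on C8 and a proton on C7 to give the β-boryl ketone F2. Oxidation with NaBO3·4H2O, which retains configuration at carbon, returns to the route at 23. In this fallback C8 and C7 are set by the ligand and the ring conformation instead of by the chair.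

**Step 11.** The basic alkenyl metal may deprotonate ketone 10 at C1, returning epimerised or conjugated ketone. The β-alkoxyalkenyl metal may also decay by proton transfer from the benzylic CH2 or by loss of geometry before it adds. The fallback introduces the C8 oxygen after ring expansion. Starting from 10, the robust 3-methylbut-1-en-2-yllithium F3 (from 2-bromo-3-methylbut-1-ene and t-BuLi, with CeCl3) would give the oxygen-free tertiary alcohol F4. KH/18-crown-6 followed by TMSCl/Et3N at −78 °C traps the ring-expanded enolate as the ten-membered trimethylsilyl enol ether F5. Saegusa–Ito oxidation (Pd(OAc)2, MeCN) gives the enone F1. Conjugate borylation to the β-boryl ketone F2 and oxidation, as above, return at 23.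

**Step 14.** Hydride transfer may not compete: hemiacetal formation between the hindered C8 hydroxyl and an electron-rich aryl aldehyde may be slow, retro-aldol opening of the ring may intervene, or residual divalent samarium may reduce the α-alkoxy ketone. The fallback separates reduction and acylation. Starting from 23, Me4NBH(OAc)3 in MeCN/AcOH at −30 °C (Evans–Saksena reduction, hydride delivered from boron bound at O8) should give the anti-diol (1(10)E,4R,5S,6R,7R,8S)-4,5-(isopropylidenedioxy)germacr-1(10)-ene-6,8-diol F6. One equivalent of 3,4,5-trimethoxybenzoyl chloride with pyridine at −20 °C should then acylate the less hindered O8, returning at 26.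

**Step 10.** Loss of HBr may give a mixture of alkene isomers, the amine may capture the α-bromo ether, or the anisyl ring may be brominated. The fallback reverses the order of events. Starting from 11, α-bromination (Br2, dioxane/Et2O, 0 °C) gives racemic 2-bromo-3-methylbutanal F7. Acetalisation with two equivalents of 12 (PPTS, MgSO4) gives 2-bromo-3-methylbutanal bis(4-methoxybenzyl) acetal F8. TMSOTf/iPr2NEt then removes one molecule of the alcohol instead of HBr, returning at 16.

**Step 18.** Under fluoride the aryl ester may shift from O8 to the freed O6, the epoxide may migrate, or cleavage at the crowded C6 may be too slow. The fallback changes the C6 protecting group to one removed oxidatively. Starting from 26, 4-methoxybenzyl trichloroacetimidate with Sc(OTf)3 (cat.) gives the C6 4-methoxybenzyl ether F9. AcOH/H2O gives the diol F10. MsCl/Et3N followed by DBU gives, through the mesylate F11, the epoxide F12. DDQ in buffered CH2Cl2 then releases 31 directly.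

## Further compounds

F1 | step 12 | (1(10)E,7Z,4R,5R)-4,5-(isopropylidenedioxy)germacra-1(10),7-dien-6-one | O=C1[C@@H]2OC(C)(C)O[C@]2(C)CC/C=C(\C)C/C=C1/C(C)C
F2 | step 12 | (1(10)E,4R,5R,7S,8S)-4,5-(isopropylidenedioxy)-8-(4,4,5,5-tetramethyl-1,3,2-dioxaborolan-2-yl)germacr-1(10)-en-6-one | CC1(C)OB(OC1(C)C)[C@H]2C/C(C)=C/CC[C@@]3(C)OC(C)(C)O[C@H]3C(=O)[C@@H]2C(C)C
F3 | step 11 | 3-methylbut-1-en-2-yllithium | [Li]C(=C)C(C)C
F4 | step 11 | (3aS,4R,5R,7aR)-2,2,7a-trimethyl-4-(3-methylbut-1-en-2-yl)-5-(prop-1-en-2-yl)hexahydro-1,3-benzodioxol-4-ol | O[C@]1(C(=C)C(C)C)[C@@H]2OC(C)(C)O[C@]2(C)CC[C@@H]1C(C)=C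
F5 | step 11 | (1(10)E,6E,4R,5R)-4,5-(isopropylidenedioxy)-6-[(trimethylsilyl)oxy]germacra-1(10),6-diene (C5 and C8 trans across C6=C7) | C1C/C(C)=C/CC[C@@]2(C)OC(C)(C)O[C@H]2/C(O[Si](C)(C)C)=C1\C(C)C
F6 | step 14 | (1(10)E,4R,5S,6R,7R,8S)-4,5-(isopropylidenedioxy)germacr-1(10)-ene-6,8-diol | O[C@H]1C/C(C)=C/CC[C@@]2(C)OC(C)(C)O[C@H]2[C@H](O)[C@@H]1C(C)C
F7 | step 10 | 2-bromo-3-methylbutanal (racemic) | CC(C)C(Br)C=O
F8 | step 10 | 2-bromo-3-methylbutanal bis(4-methoxybenzyl) acetal (racemic) | COc1ccc(COC(C(Br)C(C)C)OCc2ccc(OC)cc2)cc1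
F9 | step 18 | (1(10)E,4R,5S,6R,7R,8S)-4,5-(isopropylidenedioxy)-6-[(4-methoxybenzyl)oxy]germacr-1(10)-en-8-yl 3,4,5-trimethoxybenzoate | COc1cc(C(=O)O[C@H]2C/C(C)=C/CC[C@@]3(C)OC(C)(C)O[C@H]3[C@H](OCc4ccc(OC)cc4)[C@@H]2C(C)C)cc(OC)c1OC
F10 | step 18 | (1(10)E,4R,5S,6R,7R,8S)-4,5-dihydroxy-6-[(4-methoxybenzyl)oxy]germacr-1(10)-en-8-yl 3,4,5-trimethoxybenzoate | COc1cc(C(=O)O[C@H]2C/C(C)=C/CC[C@@](C)(O)[C@@H](O)[C@H](OCc3ccc(OC)cc3)[C@@H]2C(C)C)cc(OC)c1OC
F11 | step 18 | (1(10)E,4R,5S,6R,7R,8S)-4-hydroxy-6-[(4-methoxybenzyl)oxy]-5-[(methylsulfonyl)oxy]germacr-1(10)-en-8-yl 3,4,5-trimethoxybenzoate | COc1cc(C(=O)O[C@H]2C/C(C)=C/CC[C@@](C)(O)[C@@H](OS(C)(=O)=O)[C@H](OCc3ccc(OC)cc3)[C@@H]2C(C)C)cc(OC)c1OC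
F12 | step 18 | (1(10)E,4R,5R,6R,7R,8S)-4,5-epoxy-6-[(4-methoxybenzyl)oxy]germacr-1(10)-en-8-yl 3,4,5-trimethoxybenzoate | COc1cc(C(=O)O[C@H]2C/C(C)=C/CC[C@@]3(C)O[C@@H]3[C@H](OCc4ccc(OC)cc4)[C@@H]2C(C)C)cc(OC)c1OC
A1 | alternative 1 | open-chain (4R,5R)-4,5-epoxy aldoxime with (1(10)E) and (7Z) alkenes | ON=C[C@H]1O[C@]1(C)CC/C=C(\C)C/C=C\C(C)C
A2 | alternative 1 | isoxazoline-fused 4,5-epoxycyclodecene (C6=N–O–C8 bridge) | O1[C@H]2C/C(C)=C/CC[C@@]3(C)O[C@@H]3C(=N1)[C@@H]2C(C)C
A3 | alternative 2 | open-chain chloromethyl ketone/methyl ketone with C8 silyl ether | ClCC(=O)[C@H](C(C)C)[C@@H](O[Si](C)(C)C(C)(C)C)C/C(C)=C/CCC(C)=O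
A4 | alternative 2 | ten-membered 4,5-epoxy-6-ketone with C8 silyl ether | CC(C)(C)[Si](C)(C)O[C@H]1C/C(C)=C/CC[C@@]2(C)O[C@@H]2C(=O)[C@@H]1C(C)C
A5 | alternative 3 | open-chain dienyl vinyl iodide with C8 aryl ester and C6 triethylsilyl ether | COc1cc(C(=O)O[C@@H](C/C(C)=C/I)[C@@H](C(C)C)[C@@H](O[Si](CC)(CC)CC)/C=C(\C)C=C)cc(OC)c1OC
A6 | alternative 3 | ten-membered (E,E)-diene with C8 aryl ester and C6 triethylsilyl ether | COc1cc(C(=O)O[C@H]2C/C(C)=C/CC/C(C)=C/[C@H](O[Si](CC)(CC)CC)[C@@H]2C(C)C)cc(OC)c1OC
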